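**Retrosynthetic overview**

- The strategy rests on the tetrasubstituted C2=C3 double bond of the furan ring (O1, C2 carrying C1' of ring B, C3 carrying CH3, C3a, C7a). C2 is read as the carbonyl carbon of an aryl benzoate, C3 as the carbonyl carbon of an ortho acetyl group, and O1–C7a as the phenol C–O bond of ring A.
- Target ⇒ tris(silyl) ether (O–Si cleavage) ⇒ 2-acetylaryl benzoate (reductive titanium carbonyl–carbonyl coupling at C2=C3) ⇒ ring B benzoic acid + 2-hydroxy-4-silyloxyacetophenone (acyl–O1 ester bond).
- The crowded C2–C1' bond is never made by coupling. It is the aryl–carboxyl bond of the acid, which descends from the formyl group of 2,4,6-trihydroxybenzaldehyde through C3' prenylation, silylation at O4' and O6', neutral methylation at O2' and chlorite oxidation.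
- Ring order: both benzene rings are bought. The furan is the only ring formed, and it is closed at a carbon–carbon bond in the penultimate step.

Key step: step 7

Remark: the target has no stereocentre, and rotation about C2–C1' is taken as fast at room temperature, so no axial configuration has to be set. Prenyl = 3-methylbut-2-en-1-yl; TBS = tert-butyldimethylsilyl.

**Step 1**
Reactants: 1 2,4,6-trihydroxybenzaldehyde; 2 prenyl bromide (1-bromo-3-methylbut-2-ene)
Product: 3 2,4,6-trihydroxy-3-prenylbenzaldehyde
Conditions: KOH (1.0 equiv), H2O/MeOH, 0 °C to rt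
Reagents that add atoms: none
Why: C-alkylation of an ambident acylphloroglucinol phenoxide, in which the protic medium solvates the oxygen atoms so that the soft allylic bromide is attacked by ring carbon C3 (equivalent to C5), while one equivalent each of base and bromide at low temperature limits double and O-alkylation and leaves by-products that chromatography should remove.

**Step 2**
Reactants: 3 2,4,6-trihydroxy-3-prenylbenzaldehyde
Product: 4 4,6-bis(tert-butyldimethylsilyloxy)-2-hydroxy-3-prenylbenzaldehyde
Conditions: TBSCl (2.1 equiv), imidazole, CH2Cl2/DMF, 0 °C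
Reagents that add atoms: tert-butyldimethylsilyl chloride, CC(C)(C)[Si](C)(C)Cl
Why: Sterically and hydrogen-bond controlled phenol silylation, in which O4 is unchelated and O6 has only H5 beside it, whereas O2 is wedged between the prenyl CH2 and the formyl group and stays locked in the chelate to C=O once O6 is capped, the same site pattern that partial alkylation of 3-alkylphloroglucinol carbonyl compounds follows.

**Step 3**
Reactants: 4 4,6-bis(tert-butyldimethylsilyloxy)-2-hydroxy-3-prenylbenzaldehyde
Product: 5 4,6-bis(tert-butyldimethylsilyloxy)-2-methoxy-3-prenylbenzaldehyde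
Conditions: MeOH, PPh3, DIAD, THF, 0 °C to rt
Reagents that add atoms: methanol, CO
Why: Mitsunobu etherification, in which the acidic chelated phenol protonates the betaine and is methylated by the small methoxyphosphonium ion under essentially neutral conditions, so that no free phenoxide or carbonate base is present to cleave or scramble the aryl silyl ethers that the formyl group activates.

**Step 4**
Reactants: 5 4,6-bis(tert-butyldimethylsilyloxy)-2-methoxy-3-prenylbenzaldehyde
Product: 6 4,6-bis(tert-butyldimethylsilyloxy)-2-methoxy-3-prenylbenzoic acid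
Conditions: NaClO2, NaH2PO4, 2-methyl-2-butene (large excess), t-BuOH/THF/H2O, 0 °C to rt
Reagents that add atoms: NaClO2 (sodium chlorite), [Na+].[O-]Cl=O
Why: Pinnick oxidation, in which chlorous acid adds to the aldehyde and fragments to the acid, the large excess of 2-methyl-2-butene consumes HOCl faster than the prenyl alkene or the electron-rich C5–H can, and the phosphate buffer is too weakly acidic to remove the silyl ethers or to decarboxylate the product.

**Step 5**
Reactants: 7 2,4-dihydroxyacetophenone
Product: 8 1-[4-(tert-butyldimethylsilyloxy)-2-hydroxyphenyl]ethanone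
Conditions: TBSCl (1.05 equiv), imidazole, CH2Cl2, 0 °C to rt
Reagents that add atoms: tert-butyldimethylsilyl chloride, CC(C)(C)[Si](C)(C)Cl
Why: Selective phenol silylation, since the 2-OH is held in a strong hydrogen bond to the acetyl oxygen and one equivalent of silyl chloride should react only at the free and more acidic 4-OH.

**Step 6**
Reactants: 6 4,6-bis(tert-butyldimethylsilyloxy)-2-methoxy-3-prenylbenzoic acid; 8 1-[4-(tert-butyldimethylsilyloxy)-2-hydroxyphenyl]ethanone
Product: 10 2-acetyl-5-(tert-butyldimethylsilyloxy)phenyl 4,6-bis(tert-butyldimethylsilyloxy)-2-methoxy-3-prenylbenzoate, via acid chloride 9 (not isolated)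
Conditions: 1-chloro-N,N,2-trimethylprop-1-en-1-amine (1.05 equiv), CH2Cl2, 0 °C to rt; then 8, Et3N, DMAP (cat.), CH2Cl2, 0 °C to rt
Reagents that add atoms: none
Why: Acid chloride esterification with DMAP nucleophilic catalysis, in which the chloroenamine forms the acid chloride without releasing HCl, the three oxygen donors let the doubly ortho-substituted acyl chloride ionise easily to an acylpyridinium species, and O-aroylation of 2-hydroxyacetophenones under amine base is the standard first stage of Baker–Venkataraman sequences, whose rearrangement needs a much stronger base.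

**Step 7**
Reactants: 10 2-acetyl-5-(tert-butyldimethylsilyloxy)phenyl 4,6-bis(tert-butyldimethylsilyloxy)-2-methoxy-3-prenylbenzoate
Product: 11 6-(tert-butyldimethylsilyloxy)-2-[4,6-bis(tert-butyldimethylsilyloxy)-2-methoxy-3-prenylphenyl]-3-methylbenzofuran
Conditions: TiCl3 (6 equiv), Zn dust (12 equiv), DME, reflux, 2 h, Ar; then 10 in DME by syringe pump over 10 h at reflux (final about 0.005 M); filtration through silica gel
Reagents that add atoms: none
Why: Low-valent titanium made from TiCl3 and Zn transfers electrons to the more easily reduced aryl methyl ketone of 10, and the metal-bound ketyl carbon, the future C3, attacks the ester carbonyl carbon, the future C2, which is held close through C3a, C7a and O1. This closes the furan, the only ring formed, in a 5-exo-trig mode, and at the metal-bound 2,3-diolate stage both oxygens pass to the oxophilic titanium, with aromatisation as added driving force. The closest known reaction type is the McMurry-type titanium-induced oxo-ester cyclisation of 2-acyloxyaryl ketones to 2,3-disubstituted benzofurans, which also accepts bulky acyl groups. No stereocentre is created. The selectivity needed is intramolecular ketone–ester coupling over pinacol or alkene formation between two acetyl groups and over plain ketone reduction, and it is secured by the ortho relation of the two carbonyls, their joint binding to titanium and slow addition into excess reagent. The aryl silyl ethers, the methyl ether and the unactivated trisubstituted prenyl alkene should not be reduced, the non-aqueous work-up keeps protic acid away from the prenyl group, and partial silyl loss would be harmless because step 8 removes all three groups.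

**Step 8**
Reactants: 11 6-(tert-butyldimethylsilyloxy)-2-[4,6-bis(tert-butyldimethylsilyloxy)-2-methoxy-3-prenylphenyl]-3-methylbenzofuran
Product: 12 glycybenzofuran, 4-(6-hydroxy-3-methylbenzofuran-2-yl)-5-methoxy-6-prenylbenzene-1,3-diol
Conditions: Bu4NF (3.5 equiv), AcOH (3.5 equiv), THF, 0 °C
Reagents that add atoms: none
Why: Fluoride-induced cleavage of aryl silyl ethers driven by Si–F bond formation, with acetic acid buffering the phenoxides so that the electron-rich triphenol is not exposed to base and air, and with no strong acid present that could cyclise the C3' prenyl group onto O4' to a chroman.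

**Compound list**

1 | 2,4,6-trihydroxybenzaldehyde | O=Cc1c(O)cc(O)cc1O | starting material
2 | prenyl bromide (1-bromo-3-methylbut-2-ene) | CC(C)=CCBr | starting material
3 | 2,4,6-trihydroxy-3-prenylbenzaldehyde | O=Cc1c(O)cc(O)c(CC=C(C)C)c1O | intermediate
4 | 4,6-bis(tert-butyldimethylsilyloxy)-2-hydroxy-3-prenylbenzaldehyde | O=Cc1c(O[Si](C)(C)C(C)(C)C)cc(O[Si](C)(C)C(C)(C)C)c(CC=C(C)C)c1O | intermediate
5 | 4,6-bis(tert-butyldimethylsilyloxy)-2-methoxy-3-prenylbenzaldehyde | O=Cc1c(O[Si](C)(C)C(C)(C)C)cc(O[Si](C)(C)C(C)(C)C)c(CC=C(C)C)c1OC | intermediate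
6 | 4,6-bis(tert-butyldimethylsilyloxy)-2-methoxy-3-prenylbenzoic acid | OC(=O)c1c(O[Si](C)(C)C(C)(C)C)cc(O[Si](C)(C)C(C)(C)C)c(CC=C(C)C)c1OC | intermediate
7 | 2,4-dihydroxyacetophenone | CC(=O)c1ccc(O)cc1O | starting material
8 | 1-[4-(tert-butyldimethylsilyloxy)-2-hydroxyphenyl]ethanone | CC(=O)c1ccc(O[Si](C)(C)C(C)(C)C)cc1O | intermediate
9 | 4,6-bis(tert-butyldimethylsilyloxy)-2-methoxy-3-prenylbenzoyl chloride (not isolated) | ClC(=O)c1c(O[Si](C)(C)C(C)(C)C)cc(O[Si](C)(C)C(C)(C)C)c(CC=C(C)C)c1OC | intermediate
10 | 2-acetyl-5-(tert-butyldimethylsilyloxy)phenyl 4,6-bis(tert-butyldimethylsilyloxy)-2-methoxy-3-prenylbenzoate | CC(=O)c1ccc(O[Si](C)(C)C(C)(C)C)cc1OC(=O)c1c(OC)c(CC=C(C)C)c(O[Si](C)(C)C(C)(C)C)cc1O[Si](C)(C)C(C)(C)C | intermediate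
11 | 6-(tert-butyldimethylsilyloxy)-2-[4,6-bis(tert-butyldimethylsilyloxy)-2-methoxy-3-prenylphenyl]-3-methylbenzofuran | COc1c(CC=C(C)C)c(O[Si](C)(C)C(C)(C)C)cc(O[Si](C)(C)C(C)(C)C)c1-c1oc2cc(O[Si](C)(C)C(C)(C)C)ccc2c1C | intermediate
12 | glycybenzofuran | COc1c(CC=C(C)C)c(O)cc(O)c1-c1oc2cc(O)ccc2c1C | target

**Step count**

- Total step count: 8.
- Longest linear sequence: 7 (steps 1, 2, 3, 4, 6, 7, 8).

**Steps most likely to fail**

**Risk 1, step 7.**
- What may go wrong: attack of the reduced ketone carbon on the ester carbonyl may be slowed by the OMe and OTBS groups on both ortho positions of ring B. Intermolecular pinacol coupling or plain reduction of the acetyl group could then take over. The Lewis-acidic titanium and zinc chlorides could also strip silyl groups and let the prenyl group cyclise.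
- Fallback: it forms the same C2=C3 bond by an intramolecular Wittig reaction. It sets out from 8 (with acid chloride 9 made from 6 as in step 6) and comes back at 11.
- Course of the fallback: ketone 8 is reduced with NaBH4 in THF/EtOH at 0 °C to racemic 5-(tert-butyldimethylsilyloxy)-2-(1-hydroxyethyl)phenol F1. With PPh3·HBr in MeCN at reflux this gives, through the ortho-quinone methide, racemic [1-(4-(tert-butyldimethylsilyloxy)-2-hydroxyphenyl)ethyl]triphenylphosphonium bromide F2. This salt is O-acylated with 9 and Et3N in toluene to the aroyloxy phosphonium salt F3. More Et3N at reflux forms the ylide, which closes onto the ester carbonyl and gives 11.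

**Risk 2, step 6.**
- What may go wrong: acyl transfer at the carbonyl flanked by OMe and OTBS may be slow, so that hydrolysis of the activated acid, loss of CO2 from the electron-rich acid or silyl loss compete.
- Fallback: it moves the bond formation from the crowded acyl carbon to the aryl carbon C7a of ring A, with the carboxylate oxygen acting as the nucleophile. It sets out from 8 and 6 and comes back at 10.
- Course of the fallback: phenol 8 is converted with Tf2O and pyridine in CH2Cl2 into 2-acetyl-5-(tert-butyldimethylsilyloxy)phenyl trifluoromethanesulfonate F4. Miyaura borylation (B2pin2, PdCl2(dppf), KOAc, dioxane, 80 °C) gives 1-[4-(tert-butyldimethylsilyloxy)-2-(4,4,5,5-tetramethyl-1,3,2-dioxaborolan-2-yl)phenyl]ethanone F5. A Chan–Lam-type oxidative coupling of this boronate with acid 6 (Cu(OTf)2, urea, air, EtOAc, 60 °C) forms the O1–C7a bond and delivers 10.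

**Risk 3, step 2.**
- What may go wrong: site selectivity between O6 and O2 may be poor, or over-silylation may occur, on top of the mixtures of C- and O-alkylation expected in step 1.
- Fallback: it fixes the position of the free hydroxyl by symmetry and by a sigmatropic shift. It sets out from 1, replaces steps 1 and 2, and comes back at 4.
- Course of the fallback: aldehyde 1, whose two ortho hydroxyls are equivalent, is silylated with TBSCl (2.1 equiv) and imidazole to 4,6-bis(tert-butyldimethylsilyloxy)-2-hydroxybenzaldehyde F6. The remaining phenol is converted by Tsuji–Trost allylation with tert-butyl 2-methylbut-3-en-2-yl carbonate and Pd(PPh3)4 (zerovalent palladium) in THF at 0 °C into the tertiary ether 4,6-bis(tert-butyldimethylsilyloxy)-2-(2-methylbut-3-en-2-yloxy)benzaldehyde F7. Heating this ether in toluene or N,N-diethylaniline triggers an aromatic Claisen rearrangement to the only free ortho carbon, C3. The shift inverts the allyl unit into the prenyl group and gives 4, with the free hydroxyl necessarily next to the prenyl group.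

**Further compounds**

F1 | step 7 | 5-(tert-butyldimethylsilyloxy)-2-(1-hydroxyethyl)phenol (racemic) | CC(O)c1ccc(O[Si](C)(C)C(C)(C)C)cc1O
F2 | step 7 | [1-(4-(tert-butyldimethylsilyloxy)-2-hydroxyphenyl)ethyl]triphenylphosphonium bromide (racemic) | CC(c1ccc(O[Si](C)(C)C(C)(C)C)cc1O)[P+](c1ccccc1)(c1ccccc1)c1ccccc1.[Br-]
F3 | step 7 | [1-(2-(4,6-bis(tert-butyldimethylsilyloxy)-2-methoxy-3-prenylbenzoyloxy)-4-(tert-butyldimethylsilyloxy)phenyl)ethyl]triphenylphosphonium bromide (racemic) | CC(c1ccc(O[Si](C)(C)C(C)(C)C)cc1OC(=O)c1c(OC)c(CC=C(C)C)c(O[Si](C)(C)C(C)(C)C)cc1O[Si](C)(C)C(C)(C)C)[P+](c1ccccc1)(c1ccccc1)c1ccccc1.[Br-]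
F4 | step 6 | 2-acetyl-5-(tert-butyldimethylsilyloxy)phenyl trifluoromethanesulfonate | CC(=O)c1ccc(O[Si](C)(C)C(C)(C)C)cc1OS(=O)(=O)C(F)(F)F
F5 | step 6 | 1-[4-(tert-butyldimethylsilyloxy)-2-(4,4,5,5-tetramethyl-1,3,2-dioxaborolan-2-yl)phenyl]ethanone | CC(=O)c1ccc(O[Si](C)(C)C(C)(C)C)cc1B1OC(C)(C)C(C)(C)O1
F6 | step 2 | 4,6-bis(tert-butyldimethylsilyloxy)-2-hydroxybenzaldehyde | O=Cc1c(O)cc(O[Si](C)(C)C(C)(C)C)cc1O[Si](C)(C)C(C)(C)C
F7 | step 2 | 4,6-bis(tert-butyldimethylsilyloxy)-2-(2-methylbut-3-en-2-yloxy)benzaldehyde | O=Cc1c(OC(C)(C)C=C)cc(O[Si](C)(C)C(C)(C)C)cc1O[Si](C)(C)C(C)(C)C
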